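## The problem

The target is an unsymmetrical dimer of two trans-3,4-dibenzyl-γ-butyrolactone units. Rings A and D are 3,4-dimethoxyphenyl groups. Ring B (3-methoxy-4-aryloxyphenyl) and ring C (3-aryloxy-4-hydroxy-5-methoxyphenyl) are joined by a diaryl ether from the C4 oxygen of ring B to C3 of ring C, next to the only free phenol. No carbocycle has to be built; the task is to place two lactones, each with (3S,4S) centres, on a diaryl ether that is oxygenated on both sides of the ether bond. The two pairs of stereocentres are insulated from each other by the diaryl ether, so neither lactone can steer the other and each C4 must be set by an external chiral influence, twice and in the same sense. Within one lactone C4 can control C3: C3 sits between the lactone carbonyl and a benzylic carbon, is epimerisable and prefers to be trans to the C4 benzyl group. Sensitive points are the free phenol (to be masked until the end), the lactones (opened by hard nucleophiles), the labile C3–H, and the electron-rich arenes, which rule out strong oxidants and electrophiles late in the route. The feature that is exploited is that in each lactone C3, C4 and the outer benzylic CH2 (the one bonded to ring A or D) are three contiguous carbons, while C3 also carries the benzylic carbon of ring B or C. If that inner carbon is held as a ketone, C3, C4 and the outer CH2 can be stored as a cyclopropane fused to the lactone and activated by two carbonyl groups, which an aryl nucleophile should open at the CH2.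

## Retrosynthesis

**16 to 15.** Target 16 is first adjusted in oxidation level only. The two inner benzylic CH2 groups become aryl ketones and the phenol a benzyl ether, giving bis(β-keto lactone) 15. No skeletal bond is cut. The ketones make C3 strongly acidic, so trans is reached by equilibration, and they are the activating groups of the next cut. All three C–O functions (two C=O, one O-benzyl) should fall to one acid-promoted hydrogenolysis. The forward step must reduce a ketone para to an aryloxy group as well as one para to a benzyloxy group and leave C4 alone.

**15 to 10 and 12.** The bonds between the outer benzylic CH2 groups and rings A and D are cut, and each CH2 is reconnected to C3. This gives the bis(1-aroyl-3-oxabicyclo[3.1.0]hexan-2-one) 10 and two equivalents of the aryl Grignard reagent 12. The neighbouring cuts are less attractive: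
- Cutting C3–C(inner) means enolate coupling of a preformed chiral lactone, which needs that lactone in excess and strong base at a late stage.
- Cutting C4–CH2 means benzyl conjugate addition to a butenolide, which needs reagent control at each site.

The cyclopropane cut removes both outer arenes and reduces the stereochemical problem to one alkene-face decision per unit, because the ring-fusion carbon C5 of 10 becomes lactone C4 unchanged. The forward step must attack the cyclopropane CH2, not the ring-fusion CH and not the ketone.

**10 to 9 and 8.** Each cyclopropane is cut at both bonds to C1 (C1–C5 and C1–C6). This reveals a carbene at C1 and an allyl ester, that is bis(α-diazo-β-keto ester) 9, which comes from bis(allyl β-keto ester) 8 by diazo transfer. The cut forms the lactone and the three-membered ring together from an achiral open chain, and the ester tether enforces the cis fusion, so the catalyst only has to choose the alkene face. Alkylating a β-keto ester with an enantiopure three-carbon epoxide electrophile was rejected, because β-keto esters tend to cyclise through oxygen in that reaction. The forward step needs catalyst-controlled face selectivity at an unsubstituted allyl group, twice.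

**8 to 5 and 6.** The bonds between each aroyl carbon and its α-CH2 are cut. This leads to diacid 5, a two-carbon malonate-type unit and allyl alcohol 6. Acylation of a cyclic malonate equivalent followed by alcoholysis was preferred over a crossed Claisen condensation, since it does not depend on the low electrophilicity of alkoxy-substituted benzoates. Compound 5 is a plain benzoic acid derivative with no stereochemistry.

**5 to 4, then to 2 and 3, then to 1.** Diacid 5 is traced to dialdehyde 4 (chlorite oxidation), because the aldehydes are present in the cheapest building blocks and are not enolisable. The diaryl ether C–O bond is then cut between the ring B oxygen and C3 of ring C, giving vanillin 3 as the phenol and bromide 2, the benzyl ether of 5-bromovanillin 1. The bromide is placed on ring C because 1 already carries the halogen next to the phenol. The forward coupling must join two ortho-oxygenated partners, which is why it is placed first, on robust material.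

**12 to 11.** The Grignard reagent 12 comes from 4-bromo-1,2-dimethoxybenzene 11 by magnesium insertion.

## Roads not taken

**Alternative 1:** The cut lies inside a four-membered ring. The O1–C5 bond of a monomeric lactone is traced back to a C–C bond of the prochiral cyclobutanone A2, and the C3–C(inner benzylic) bonds are cut so that the diaryl ether core arrives later as a bis-electrophile. In the forward direction a Baeyer–Villiger monooxygenase would insert oxygen into one of the two enantiotopic C(O)–CH2 bonds of A2 to give the (S)-lactone A1. The enolate of A1 would then be joined twice to a core such as dialdehyde 4 (aldol, then hydrogenolysis).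
- Merits: a single simple stereocentre is made catalytically on a small symmetric substrate; the trans relationship follows from anti attack on a β-substituted lactone enolate; on paper the sequence is about two operations shorter than the chosen one.
- Weak points: the enantiopreference of such enzymes toward 3-benzylcyclobutanones depends on the enzyme, so the (S) sense has to be found by screening and cofactor recycling set up; A1 is then needed in more than two equivalents for a twofold cryogenic coupling at the end, where mono-adducts cost material.
- Comparison: in step count and in the reliability of the late C–C bond formation this road is at least as good. The chosen plan sets against it that it needs no biocatalyst, that both C4 centres are fixed by one small-molecule catalyst on the assembled core, and that rings A and D enter last from an achiral Grignard reagent. A1 is kept in reserve, since the chiral pool also leads to it.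

**Alternative 2:** The C3–C4 bond of each lactone is cut and each lactone opened to a γ,δ-unsaturated acid. The precursor is then the bis-ester A4 of the diaryl ether bis(3-arylpropanoic acid) with an (S,E)-configured secondary allylic alcohol. In the forward direction, twofold enolisation and silylation followed by two Ireland–Claisen rearrangements through chair transition states would give bis-acid A3 with all four stereocentres. Each propenyl group must then be cleaved to a hydroxymethyl group and lactonised.
- Merits: both centres of each pair are set in one suprafacial event with reliable 1,3-chirality transfer; C3 is fixed kinetically, not by equilibration; the key step needs no metal.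
- Weak points: the relative configuration depends on the geometry of the silyl ketene acetal, which for a simple 3-arylpropanoate is only moderately controlled and must be right twice; two equivalents of a chiral allylic alcohol have to be prepared; the alkene cleavage must spare four electron-rich arenes, and cleavage, reduction and lactonisation add operations after the key step.
- Comparison: this road is better in that C3 does not rest on a thermodynamic preference. The chosen plan sets against it a single operation after the key step, catalytic chirality in place of stoichiometric chirality, and a trans preference of the β-keto lactone that is pronounced and easily reached.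

**Alternative 3:** Each lactone is cut at O1–C2 and C2–C3, taking out the carbonyl carbon as CO. This leads to the bis(homopropargylic alcohol) A6, in which rings B and C carry the alkynes. In the forward direction palladium-catalysed cyclocarbonylation would give the bis[(E)-benzylidene lactone] A5 (syn addition across each alkyne, CO insertion, ring closure by the hydroxyl group). Hydrogenation would then create C3.
- Merits: both lactone rings are closed and C2 is brought in from CO in one step; the assembly of A6 is convergent.
- Weak points: C3 is planar in A5, and hydrogen is delivered to the exocyclic alkene from the face away from the C4 benzyl group, which leads to the cis lactone, so an epimerisation is obligatory; A6 needs an enantiopure 2-substituted but-3-yn-1-ol and a dihalo diaryl ether, each taking several steps; the carbonylation must be regioselective on two aryl alkynes under CO pressure.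
- Comparison: after the key step this road is as short as the chosen one, and it is more atom-economic in building the lactone. The chosen plan sets against it that C4 comes from a catalytic step on material that already carries the core, not from a separately made chiral fragment, and that C3 emerges trans without passing through the cis isomer.

Key step: step 8

Remark on configuration: the target is taken as the all-(S) isomer with both lactones trans. The descriptor 3R in compound 15 reflects only the higher priority of the aroyl carbon; the spatial arrangement is that of 16.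

Assumption: [Co(Por*)] denotes the divalent cobalt complex of a D2-symmetric chiral amidoporphyrin dianion Por* (meso-aryl groups carrying chiral cyclopropanecarboxamide units). The antipode that delivers the (1R,5S) lactone is used; its sense of induction is to be confirmed on a mono-aroyl model before 9 is committed.

## Route

Step 1
Reactants: 1 5-bromovanillin (3-bromo-4-hydroxy-5-methoxybenzaldehyde)
Product: 2 4-(benzyloxy)-3-bromo-5-methoxybenzaldehyde
Conditions: BnBr, K2CO3, DMF, 60 °C
Reagents that add atoms: benzyl bromide, BrCc1ccccc1
Why: Williamson ether synthesis on a phenoxide acidified by the para formyl group; the benzyl ether should survive the copper, carbene and cuprate steps and leave in the final hydrogenolysis.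

Step 2
Reactants: 2 4-(benzyloxy)-3-bromo-5-methoxybenzaldehyde; 3 vanillin (4-hydroxy-3-methoxybenzaldehyde)
Product: 4 4-(benzyloxy)-3-(4-formyl-2-methoxyphenoxy)-5-methoxybenzaldehyde
Conditions: CuI (10 mol%), picolinic acid (20 mol%), K3PO4, DMSO, 90 °C
Reagents that add atoms: none
Why: Ullmann-type C–O coupling; copper/picolinate catalysis is a known way to join ortho-substituted phenols with ortho-substituted aryl bromides, and both formyl groups are non-enolisable and tolerate phosphate base.

Step 3
Reactants: 4 4-(benzyloxy)-3-(4-formyl-2-methoxyphenoxy)-5-methoxybenzaldehyde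
Product: 5 4-(benzyloxy)-3-(4-carboxy-2-methoxyphenoxy)-5-methoxybenzoic acid
Conditions: NaClO2, NaH2PO4, 2-methyl-2-butene, t-BuOH/THF/H2O, rt
Reagents that add atoms: sodium chlorite, [Na+].[O-]Cl=O
Why: Pinnick oxidation of both aryl aldehydes; the alkene scavenger removes hypochlorous acid, so the electron-rich rings should not be chlorinated.

Step 4
Reactants: 5 4-(benzyloxy)-3-(4-carboxy-2-methoxyphenoxy)-5-methoxybenzoic acid; 6 allyl alcohol
Product: 8 allyl 3-{4-[5-(3-(allyloxy)-3-oxopropanoyl)-2-(benzyloxy)-3-methoxyphenoxy]-3-methoxyphenyl}-3-oxopropanoate, via bis(acyl Meldrum's acid) 7 (not isolated)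
Conditions: Meldrum's acid, EDC·HCl, DMAP, CH2Cl2, 0 °C to rt; then 6, toluene, 100 °C
Reagents that add atoms: Meldrum's acid, CC1(C)OC(=O)CC(=O)O1
Why: Oikawa–Yonemitsu β-keto ester synthesis: carbodiimide-mediated C-acylation of Meldrum's acid at both carboxyl groups, then thermal loss of acetone and CO2 to acyl ketenes that are trapped by allyl alcohol.

Step 5
Reactants: 8 allyl 3-{4-[5-(3-(allyloxy)-3-oxopropanoyl)-2-(benzyloxy)-3-methoxyphenoxy]-3-methoxyphenyl}-3-oxopropanoate
Product: 9 allyl 2-diazo-3-{4-[5-(3-(allyloxy)-2-diazo-3-oxopropanoyl)-2-(benzyloxy)-3-methoxyphenoxy]-3-methoxyphenyl}-3-oxopropanoate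
Conditions: p-ABSA, Et3N, MeCN, 0 °C to rt
Reagents that add atoms: 4-acetamidobenzenesulfonyl azide, CC(=O)Nc1ccc(cc1)S(=O)(=O)N=[N+]=[N-]
Why: Regitz diazo transfer to the two doubly activated methylene groups; an amine base suffices and the allyl esters and benzyl ether are inert.

Step 6
Reactants: 9 allyl 2-diazo-3-{4-[5-(3-(allyloxy)-2-diazo-3-oxopropanoyl)-2-(benzyloxy)-3-methoxyphenoxy]-3-methoxyphenyl}-3-oxopropanoate
Product: 10 (1R,5S)-1-{4-[2-(benzyloxy)-3-methoxy-5-((1R,5S)-2-oxo-3-oxabicyclo[3.1.0]hexane-1-carbonyl)phenoxy]-3-methoxybenzoyl}-3-oxabicyclo[3.1.0]hexan-2-one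
Conditions: [Co(Por*)] (5 mol%), toluene, 40 °C
Reagents that add atoms: none
Why: Catalytic asymmetric intramolecular cyclopropanation of allyl α-acyl-diazoacetates by cobalt metalloradical catalysis, a known reaction of diazo esters carrying a second acceptor; each cobalt-bound carbene radical adds across its own allyl double bond through the ester tether, which enforces the cis fusion so that C1 and C5 are set together. The chiral porphyrin pocket, hydrogen-bonded through its amide N–H groups to the two carbonyl groups of the carbene, should select the alkene face that gives (1R,5S) at both units; a wrong-face event at either site would give a separable diastereomer of 10.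

Step 7
Reactants: 11 4-bromo-1,2-dimethoxybenzene
Product: 12 3,4-dimethoxyphenylmagnesium bromide (THF solution)
Conditions: Mg, I2 (cat.), THF, 40 °C
Reagents that add atoms: magnesium, [Mg]
Why: Grignard formation by insertion of magnesium into the aryl C–Br bond; the reagent is titrated and used as a solution.

Step 8
Reactants: 10 (1R,5S)-1-{4-[2-(benzyloxy)-3-methoxy-5-((1R,5S)-2-oxo-3-oxabicyclo[3.1.0]hexane-1-carbonyl)phenoxy]-3-methoxybenzoyl}-3-oxabicyclo[3.1.0]hexan-2-one; 12 3,4-dimethoxyphenylmagnesium bromide
Product: 15 (3R,4S)-3-{4-[2-(benzyloxy)-5-((3R,4S)-4-(3,4-dimethoxybenzyl)-2-oxotetrahydrofuran-3-carbonyl)-3-methoxyphenoxy]-3-methoxybenzoyl}-4-(3,4-dimethoxybenzyl)dihydrofuran-2(3H)-one, via bromomagnesium diarylcuprate 13 (not isolated), via bis(bromomagnesium enolate) 14 (not isolated)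
Conditions: CuBr·SMe2 (3 equiv), 12 (6 equiv), THF/Me2S, −40 °C; then 10, −40 to 0 °C; then 1 M HCl
Reagents that add atoms: none
Why: Homoconjugate addition of an organocuprate to a cyclopropane activated geminally by two carbonyl groups, the reaction type established for 2-oxo-3-oxabicyclo[3.1.0]hexane-1-carbonyl compounds. The preformed diarylcuprate 13 attacks the unsubstituted cyclopropane carbon C6 from the side opposite C1 in an SN2-like substitution followed by reductive elimination, forming the aryl–CH2 bond, breaking C1–C6 and releasing the magnesium enolate of the β-keto lactone; this happens once at each unit to give 14. No ring is closed; one three-membered ring is opened at each site and the lactones stay intact. C5 of each bicycle is neither attacked nor deprotonated and becomes lactone C4 with unchanged configuration (S). The new stereocentre C3 arises only on protonation of 14: the β-keto lactone is configurationally labile and should settle with the aroyl group trans to the C4 benzyl group, that is (3R,4S). Regioselectivity for C6 over C5 rests on the steric difference between a CH2 and a ring-fusion CH and on orbital alignment, since the C1–C6 bond stands out of the lactone plane and overlaps with the lactone carbonyl π*, whereas the C1–C5 bond lies in that plane. Chemoselectivity for the cyclopropane over the ketones rests on the soft cuprate, the absence of free Grignard reagent at low temperature and the hindered, conjugated ketone; after opening, the carbonyl groups are masked as the enolate.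

Step 9
Reactants: 15 (3R,4S)-3-{4-[2-(benzyloxy)-5-((3R,4S)-4-(3,4-dimethoxybenzyl)-2-oxotetrahydrofuran-3-carbonyl)-3-methoxyphenoxy]-3-methoxybenzoyl}-4-(3,4-dimethoxybenzyl)dihydrofuran-2(3H)-one
Product: 16 (3S,4S)-4-(3,4-dimethoxybenzyl)-3-{4-[5-(((3S,4S)-4-(3,4-dimethoxybenzyl)-2-oxotetrahydrofuran-3-yl)methyl)-2-hydroxy-3-methoxyphenoxy]-3-methoxybenzyl}dihydrofuran-2(3H)-one (CNP0183104.1)
Conditions: H2 (3 atm), 10% Pd/C, HClO4 (cat.), AcOH, rt; then DBU, toluene, 50 °C
Reagents that add atoms: none
Why: Acid-promoted catalytic hydrogenolysis: each aryl ketone is reduced to the benzylic alcohol and then to CH2 with assistance from the para oxygen substituent, and the benzyl ether is cleaved in the same operation. C4 is not touched; any C3 epimer formed by way of a benzylidene lactone should be returned to the more stable trans lactone by the amidine base.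

## Compound list

1 | 5-bromovanillin (3-bromo-4-hydroxy-5-methoxybenzaldehyde) | COc1cc(C=O)cc(Br)c1O | starting material
2 | 4-(benzyloxy)-3-bromo-5-methoxybenzaldehyde | COc1cc(C=O)cc(Br)c1OCc1ccccc1 | intermediate
3 | vanillin (4-hydroxy-3-methoxybenzaldehyde) | COc1cc(C=O)ccc1O | starting material
4 | 4-(benzyloxy)-3-(4-formyl-2-methoxyphenoxy)-5-methoxybenzaldehyde | COc1cc(C=O)ccc1Oc1cc(C=O)cc(OC)c1OCc1ccccc1 | intermediate
5 | 4-(benzyloxy)-3-(4-carboxy-2-methoxyphenoxy)-5-methoxybenzoic acid | COc1cc(C(=O)O)ccc1Oc1cc(C(=O)O)cc(OC)c1OCc1ccccc1 | intermediate
6 | allyl alcohol (prop-2-en-1-ol) | OCC=C | starting material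
7 | bis(acyl Meldrum's acid): both carboxyl groups of 5 as 5-[aryl(hydroxy)methylene]-2,2-dimethyl-1,3-dioxane-4,6-dione units (formed in the flask) | COc1cc(C(O)=C2C(=O)OC(C)(C)OC2=O)ccc1Oc1cc(C(O)=C2C(=O)OC(C)(C)OC2=O)cc(OC)c1OCc1ccccc1 | intermediate
8 | allyl 3-{4-[5-(3-(allyloxy)-3-oxopropanoyl)-2-(benzyloxy)-3-methoxyphenoxy]-3-methoxyphenyl}-3-oxopropanoate | COc1cc(C(=O)CC(=O)OCC=C)ccc1Oc1cc(C(=O)CC(=O)OCC=C)cc(OC)c1OCc1ccccc1 | intermediate
9 | allyl 2-diazo-3-{4-[5-(3-(allyloxy)-2-diazo-3-oxopropanoyl)-2-(benzyloxy)-3-methoxyphenoxy]-3-methoxyphenyl}-3-oxopropanoate | COc1cc(C(=O)C(=[N+]=[N-])C(=O)OCC=C)ccc1Oc1cc(C(=O)C(=[N+]=[N-])C(=O)OCC=C)cc(OC)c1OCc1ccccc1 | intermediate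
10 | (1R,5S)-1-{4-[2-(benzyloxy)-3-methoxy-5-((1R,5S)-2-oxo-3-oxabicyclo[3.1.0]hexane-1-carbonyl)phenoxy]-3-methoxybenzoyl}-3-oxabicyclo[3.1.0]hexan-2-one | O=C1OC[C@H]2C[C@@]12C(=O)c1ccc(Oc2cc(C(=O)[C@@]34C[C@@H]3COC4=O)cc(OC)c2OCc2ccccc2)c(OC)c1 | intermediate
11 | 4-bromo-1,2-dimethoxybenzene | COc1ccc(Br)cc1OC | starting material
12 | 3,4-dimethoxyphenylmagnesium bromide | COc1ccc([Mg]Br)cc1OC | intermediate
13 | bromomagnesium bis(3,4-dimethoxyphenyl)cuprate (formed in the flask) | COc1ccc([Cu-]c2ccc(OC)c(OC)c2)cc1OC.[Mg+]Br | intermediate
14 | bis(bromomagnesium enolate) of 15, (4S) at both lactones (formed in the flask) | COc1ccc(C[C@@H]2COC(=O)C2=C(O[Mg]Br)c2ccc(Oc3cc(C(O[Mg]Br)=C4C(=O)OC[C@H]4Cc4ccc(OC)c(OC)c4)cc(OC)c3OCc3ccccc3)c(OC)c2)cc1OC | intermediate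
15 | (3R,4S)-3-{4-[2-(benzyloxy)-5-((3R,4S)-4-(3,4-dimethoxybenzyl)-2-oxotetrahydrofuran-3-carbonyl)-3-methoxyphenoxy]-3-methoxybenzoyl}-4-(3,4-dimethoxybenzyl)dihydrofuran-2(3H)-one | COc1ccc(C[C@@H]2COC(=O)[C@H]2C(=O)c2ccc(Oc3cc(C(=O)[C@@H]4C(=O)OC[C@H]4Cc4ccc(OC)c(OC)c4)cc(OC)c3OCc5ccccc5)c(OC)c2)cc1OC | intermediate
16 | (3S,4S)-4-(3,4-dimethoxybenzyl)-3-{4-[5-(((3S,4S)-4-(3,4-dimethoxybenzyl)-2-oxotetrahydrofuran-3-yl)methyl)-2-hydroxy-3-methoxyphenoxy]-3-methoxybenzyl}dihydrofuran-2(3H)-one | COc1ccc(C[C@@H]2COC(=O)[C@H]2Cc2ccc(Oc3cc(C[C@@H]4C(=O)OC[C@H]4Cc4ccc(OC)c(OC)c4)cc(OC)c3O)c(OC)c2)cc1OC | target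

## Step count and least certain steps

Total step count: 9. Longest linear sequence: 8 (steps 1 to 6, 8 and 9; step 7 prepares the Grignard reagent on a side branch).

**Step 8 (key step).** The most likely failure is 1,2-addition of an aryl–metal species to the aryl ketones before the ring opens, or stalling after the first opening because the mono-enolate aggregates. The fallback sets out from 10 and comes back at 15, and delivers the aryl group by nickel-catalysed ring-opening cross-coupling in place of nucleophilic substitution. Reagent 12 is transmetalated with ZnBr2 to 3,4-dimethoxyphenylzinc bromide F1, which does not add to ketones. A low-valent nickel/2,2':6',2''-terpyridine catalyst generated from NiBr2(dme) should insert into the less hindered C1–C6 bond of each ketone-activated cyclopropane in the presence of TMSCl. Transmetalation and reductive elimination would give the bis(trimethylsilyl enol ether) F2, and dilute HCl in THF would hydrolyse it to 15.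

**Step 6.** The most likely failure is poor facial selectivity at the unsubstituted allyl terminus, which offers the catalyst little to differentiate and which, over two independent events, leaks into diastereomers of 10; a sluggish second carbene transfer is the other risk. The fallback sets out from 4 and comes back at 16, and takes the chirality from the chiral pool instead of a catalyst.
- Diethyl malonate and (S)-epichlorohydrin (NaOEt, EtOH) give ethyl (1R,5S)-2-oxo-3-oxabicyclo[3.1.0]hexane-1-carboxylate F3.
- The same strain-release arylation with 12 and catalytic CuI, here on the ester-activated lactone where it is established, gives ethyl (3R,4S)-4-(3,4-dimethoxybenzyl)-2-oxotetrahydrofuran-3-carboxylate F4.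
- Krapcho dealkoxycarbonylation (LiCl, wet DMSO, heat) gives (S)-4-(3,4-dimethoxybenzyl)dihydrofuran-2(3H)-one F5, the lactone labelled A1 above.
- Its lithium enolate (LiHMDS, THF, −78 °C) adds twice to dialdehyde 4, anti to the C4 substituent, to give the bis(aldol) adduct F6.
- Hydrogenolysis under the conditions of step 9 removes both benzylic hydroxyl groups and the benzyl ether to give 16.

**Step 2.** The most likely failure is slow C–O bond formation between an ortho-alkoxy aryl bromide and an electron-poor ortho-methoxy phenoxide, with protodebromination taking over. The fallback sets out from 2 and comes back at 4, and inverts the polarity of the ether synthesis. Miyaura borylation of 2 (B2pin2, Pd(dppf)Cl2, KOAc, dioxane) gives 4-(benzyloxy)-3-methoxy-5-(4,4,5,5-tetramethyl-1,3,2-dioxaborolan-2-yl)benzaldehyde F7. Oxidation with NaBO3·4H2O in THF/H2O gives 4-(benzyloxy)-3-hydroxy-5-methoxybenzaldehyde F8. Its phenoxide (K2CO3, DMF, 100 °C) displaces fluoride from commercial 4-fluoro-3-methoxybenzaldehyde in a nucleophilic aromatic substitution activated by the para formyl group, giving 4.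

**Step 9.** The most likely failure is incomplete hydrogenolysis at the ring B benzylic position, which has only a para aryloxy group to assist C–O cleavage. The other risk is scrambling of C3 by dehydration to a benzylidene lactone followed by hydrogen delivery anti to the C4 substituent; the DBU stage is meant to correct this. The fallback sets out from 15 and comes back at 16, and separates deoxygenation from debenzylation. Ionic hydrogenation (Et3SiH, TFA, CH2Cl2) reduces both aryl ketones through benzylic cations to give the O-benzyl ether of the target, F9. Neutral hydrogenolysis (H2, Pd/C, EtOAc/EtOH) then removes the benzyl group to give 16.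

## Further compounds

F1 | step 8 | 3,4-dimethoxyphenylzinc bromide | COc1ccc([Zn]Br)cc1OC
F2 | step 8 | bis(trimethylsilyl enol ether) of 15, (4S) at both lactones | COc1ccc(C[C@@H]2COC(=O)C2=C(O[Si](C)(C)C)c2ccc(Oc3cc(C(O[Si](C)(C)C)=C4C(=O)OC[C@H]4Cc4ccc(OC)c(OC)c4)cc(OC)c3OCc3ccccc3)c(OC)c2)cc1OC
F3 | step 6 | ethyl (1R,5S)-2-oxo-3-oxabicyclo[3.1.0]hexane-1-carboxylate | O=C1OC[C@H]2C[C@@]12C(=O)OCC
F4 | step 6 | ethyl (3R,4S)-4-(3,4-dimethoxybenzyl)-2-oxotetrahydrofuran-3-carboxylate | COc1ccc(C[C@@H]2COC(=O)[C@H]2C(=O)OCC)cc1OC
F5 | step 6 | (S)-4-(3,4-dimethoxybenzyl)dihydrofuran-2(3H)-one | COc1ccc(C[C@@H]2COC(=O)C2)cc1OC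
F6 | step 6 | bis(aldol) adduct of F5 with 4: (3R,4S)-3-[aryl(hydroxy)methyl]-4-(3,4-dimethoxybenzyl)lactone at both sites, carbinol centres as a mixture | COc1ccc(C[C@@H]2COC(=O)[C@H]2C(O)c2ccc(Oc3cc(C(O)[C@@H]4C(=O)OC[C@H]4Cc4ccc(OC)c(OC)c4)cc(OC)c3OCc3ccccc3)c(OC)c2)cc1OC
F7 | step 2 | 4-(benzyloxy)-3-methoxy-5-(4,4,5,5-tetramethyl-1,3,2-dioxaborolan-2-yl)benzaldehyde | COc1cc(C=O)cc(B2OC(C)(C)C(C)(C)O2)c1OCc1ccccc1
F8 | step 2 | 4-(benzyloxy)-3-hydroxy-5-methoxybenzaldehyde | COc1cc(C=O)cc(O)c1OCc1ccccc1
F9 | step 9 | O-benzyl ether of the target, (3S,4S) at both lactones | COc1ccc(C[C@@H]2COC(=O)[C@H]2Cc2ccc(Oc3cc(C[C@@H]4C(=O)OC[C@H]4Cc4ccc(OC)c(OC)c4)cc(OC)c3OCc3ccccc3)c(OC)c2)cc1OC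
A1 | alternative 1 | (S)-4-(3,4-dimethoxybenzyl)dihydrofuran-2(3H)-one | COc1ccc(C[C@@H]2COC(=O)C2)cc1OC
A2 | alternative 1 | 3-(3,4-dimethoxybenzyl)cyclobutan-1-one | COc1ccc(CC2CC(=O)C2)cc1OC
A3 | alternative 2 | bis(2,3-syn 2-arylmethyl-3-(3,4-dimethoxybenzyl)hex-4-enoic acid) on the benzyl-protected diaryl ether | COc1ccc(C[C@H](/C=C/C)[C@@H](C(=O)O)Cc2ccc(Oc3cc(C[C@H](C(=O)O)[C@@H](/C=C/C)Cc4ccc(OC)c(OC)c4)cc(OC)c3OCc5ccccc5)c(OC)c2)cc1OC
A4 | alternative 2 | bis[(S,E)-5-(3,4-dimethoxyphenyl)pent-3-en-2-yl] ester of the benzyl-protected diaryl ether bis(3-arylpropanoic acid) | C[C@H](OC(=O)CCc1ccc(Oc2cc(CCC(=O)O[C@@H](C)/C=C/Cc3ccc(OC)c(OC)c3)cc(OC)c2OCc2ccccc2)c(OC)c1)/C=C/Cc1ccc(OC)c(OC)c1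
A5 | alternative 3 | bis[(E)-3-arylidene-(4S)-4-(3,4-dimethoxybenzyl)lactone] of the benzyl-protected diaryl ether | COc1ccc(C[C@@H]2COC(=O)/C2=C/c2ccc(Oc3cc(/C=C4/C(=O)OC[C@H]4Cc4ccc(OC)c(OC)c4)cc(OC)c3OCc5ccccc5)c(OC)c2)cc1OC
A6 | alternative 3 | bis[(S)-4-aryl-2-(3,4-dimethoxybenzyl)but-3-yn-1-ol] of the benzyl-protected diaryl ether | COc1ccc(C[C@H](CO)C#Cc2ccc(Oc3cc(C#C[C@@H](CO)Cc4ccc(OC)c(OC)c4)cc(OC)c3OCc3ccccc3)c(OC)c2)cc1OC
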